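Amounts opened the meeting: the flasks differ in free base and in time, as listed.

| flask | electrophile | free base | protonated nucleophile | remark | time |
|---|---|---|---|---|---|
| north-west | 22 mM | 1.1 equiv | 1.2 equiv | run made earlier |  |
| west | 22 mM | 2.3 equiv | 1.2 equiv | run made earlier |  |
| spring | 22 mM | 1.00 equiv | 1.20 equiv |  | 20 h |
| autumn | 22 mM | 1.50 equiv | 1.20 equiv |  | 20 h |

- north-west (time / h: electrophile / %, product / %): 1.00: 96.2, 0; 2.00: 95.3, 2.9; 4.00: 90.5, 3.9; 8.00: 89.6, 7.3; 15.0: 84.3, 13.3
- west (time / h: electrophile / %, product / %): 1.33: 95.5, 1.9; 4.00: 92.6, 4.3; 6.00: 90.2, 6.5; 10.0: 86.4, 12.5; 15.0: 81.5, 17.0

(standard deviation of a reading: 1 percentage point)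

- what has gone from electrophile into another species counts as reacted, even if it can come back

- part of the electrophile that has reacted at the end, spring
- part of the electrophile that has reacted at the end, autumn
- what raising the equivalents of free base from its lowest to its highest value here does to the part of the electrophile that has reacted (changes below 5 percentage points count as none) (it falls / no change / it rises)

The bench chemist reported that product climbs steadily in both earlier runs, to 13.3% at 15.0 h in the north-west run and to 17.0% at 15.0 h in the west run.

The kineticist argued that the concentration to look for is c(nucleophile): while it holds level, the rate follows the electrophile at first order. She proposed carrying one number, the hourly share, which is minus the logarithm of the part not yet product, divided by the time (a pseudo-first-order constant). It came to 0.00951 /h in the north-west run and 0.0124 /h in the west run, so 2.09 times the free base went with 1.30 times the share.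

As her own reckoning she drew a straight line between the two runs. For spring, slightly outside them, it gave 0.00927 /h, and for autumn an hourly share at 1.50 equiv of 0.0105 /h. Over 20 h that means 16.9% and 18.9% product. The gap of 2 percentage points is less than the 5 points that counts, so, taking any side loss as equal in both flasks, she expected no change.

The forecast differed on the trend. It gave 19% for spring, 22.5% for autumn and "it rises", holding that the rate “looks like a saturating acid–base pre-equilibrium that frees the nucleophile”. Its rise was reckoned up to 2.3 equiv, while these flasks stop at 1.50 equiv.

The flasks give 18.4% for spring and 20.3% for autumn, a change of 1.9 points: no change.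

    electrophile + nucleophile → acid set free + product (k = 14.4 /M/h)
    nucleophile + acid set free ⇌ protonated nucleophile, settled at all times (K = 64000 /M)
    acid set free + free base ⇌ salt of the base (K = 9500 /M, k = 25.3 /M/h)
    electrophile + acid set free ⇌ idle adduct, settled at all times (K = 56.0 /M)

The neighbouring flask is the autumn flask left until 30 h, all amounts held. The hourly share of 0.0105 /h over that time reckons 27.0% product, and the flask holds 24.7%. Its own reading gives a share of 0.00947 /h, lower than the carried one. In this autumn recipe c(nucleophile) stood at 0.689 mM at 10.0 h, 0.640 mM at 20.0 h and 0.597 mM at 30.0 h. At 30.0 h the neighbouring flask shows 26.9% of the electrophile charged as reacted, with idle adduct standing at 2.18% of the electrophile charged.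

All runs are calculated with constants of no real substance.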